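A direct plan would buy the ring system as 5-bromobenzofuran-3(2H)-one A1, reduce its ketone to the (S) configuration with RuCl[(R,R)-TsDPEN](p-cymene), hang a diazo phosphonoacetyl group on O3 and close the cis-fused phosphono lactone A2 by C–H insertion at C2 with Rh2(O2CC7H15)4 (divalent rhodium).
It would then turn the bromide of A2 into the acetyl group by a tin coupling, reduce it, silylate, methylenate to the lactone A3, open A3 with KOH/MeI to the hydroxy acrylate A4, then acetylate, desilylate and angeloylate (about twelve steps from A1).
Weak point 1, the hydroxide opening of the α-methylene lactone A3: hydroxide can add to the exo-methylene, the enolate can expel O1 by E1cB, and the cis hydroxy ester A4 closes back to the lactone, all on a late and sensitive intermediate.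
Weak point 2, the stretch after the ring closure: a bromide-to-acetyl exchange through tin, a silyl group put on and taken off, and a lactone made only to be opened, seven steps that form no bond of the skeleton.
Weak point 3, the carbenoid C–H insertion that makes C2–Cα: β-lactone formation, arene cyclopropanation and carbene dimerisation compete, and C2 is only relayed from the C3 alcohol made from A1, a benzofuranol that dehydrates easily to the benzofuran.

**Retrosynthetic overview**
1. The array C3(O)–C2–Cα(=CH2)CO2Me on the dihydrofuran ring is the retron of a carbonyl 2-(alkoxycarbonyl)allylation, and C2 also carries O1, so the allyl unit can hang on the phenol oxygen of a salicylaldehyde.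
2. Key disconnection C2–C3: an intramolecular, enantioselective chromium-catalysed allylation joins the formyl carbon (C3) to the β-carbon of a β-aryloxyacrylate (C2). Both carbons are electrophilic, and the allylchromium species reverses the polarity of C2.
3. Ring order: the benzene ring is bought with its acetyl and formyl groups (5-acetylsalicylaldehyde). The dihydrofuran ring is the only ring made, closed at C2–C3 in a step that also sets C2 and C3 (cis), unveils the acrylate and silylates O3.
4. The precursor 7 is achiral and open-chain at the future ring, three steps from methyl 2-(bromomethyl)acrylate. After the key step only the side chain (reduction, angeloylation) and the O3 silyl-to-acetyl exchange remain.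
5. No lactone is ever formed, so there is no hydroxide opening. There is no tin coupling, and the one silyl group arrives with the key step.

Key step: step 4

The ligand of step 4 is used as the enantiomer that sends the allyl unit to the Re face of the formyl group.

Step 1
Reactants: 1 methyl 2-(bromomethyl)acrylate
Product: 3 methyl (Z)-3-bromo-2-(bromomethyl)acrylate, via tribromo ester 2 (not isolated)
Conditions: Br2 (1.05 equiv), CH2Cl2, rt; then Et3N (1.1 equiv), 0 °C
Reagents that add atoms: bromine, BrBr
Why: Bromination–dehydrobromination, in which bromine adds to the acrylate and E2 loss of HBr from the tribromo ester can give only one constitution because its only β-hydrogens sit on two equivalent CH2Br groups; the alkene geometry is not carried into the target.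

Step 2
Reactants: 3 methyl (Z)-3-bromo-2-(bromomethyl)acrylate; 4 5-acetyl-2-hydroxybenzaldehyde (5-acetylsalicylaldehyde)
Product: 6 methyl (E)-2-(acetoxymethyl)-3-(4-acetyl-2-formylphenoxy)acrylate, via acetoxymethyl bromoacrylate 5 (not isolated)
Conditions: KOAc (1.05 equiv), DMF, 0 °C → rt; then 4 (0.9 equiv), K2CO3 (1.5 equiv), rt → 40 °C
Reagents that add atoms: potassium acetate, CC(=O)[O-].[K+]
Why: SN2 displacement of the allylic bromide by acetate blocks that position, after which nucleophilic vinylic substitution (conjugate addition–elimination) of the phenoxide of 4 at the β-bromoacrylate should expel bromide, a far better leaving group than acetate, and give the enol ether with the aryloxy group trans to the ester.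

Step 3
Reactants: 6 methyl (E)-2-(acetoxymethyl)-3-(4-acetyl-2-formylphenoxy)acrylate
Product: 7 methyl (Z)-2-(bromomethyl)-3-(4-acetyl-2-formylphenoxy)acrylate
Conditions: MgBr2·OEt2 (2 equiv), CH2Cl2, 0 °C → rt
Reagents that add atoms: magnesium bromide, [Mg+2].[Br-].[Br-]
Why: Lewis-acid-assisted substitution of an allylic acetate by bromide, the conversion known for Morita–Baylis–Hillman acetates, helped here because the γ-aryloxy group makes the acetate a vinylogous acetal, with bromide returning at the CH2 end to give the conjugated allylic bromide.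

Step 4
Reactants: 7 methyl (Z)-2-(bromomethyl)-3-(4-acetyl-2-formylphenoxy)acrylate
Product: 8 methyl 2-[(2S,3S)-5-acetyl-3-(triethylsilyloxy)-2,3-dihydrobenzofuran-2-yl]acrylate
Conditions: CrCl2 (10 mol %), C2-symmetric 3,6-diphenyl-1,8-bis(4-isopropyl-4,5-dihydrooxazol-2-yl)-9H-carbazole (11 mol %; ligand enantiomer chosen for (2S,3S)-8), iPr2NEt (20 mol %), Mn powder (3 equiv), Et3SiCl (2.5 equiv), THF, slow addition of 7 to 0.01 M, 0 °C → rt
Reagents that add atoms: chlorotriethylsilane, CC[Si](Cl)(CC)CC
Why: Proposed new method: Divalent chromium, regenerated from the trivalent state by manganese metal, should reduce the allylic C–Br bond of 7 to a ligand-bound allylchromium species (trivalent chromium) that binds the formyl oxygen and delivers its γ-carbon, the one that bears the aryloxy group, to the formyl carbon through a six-membered metal-bridged transition state, after which Et3SiCl silylates the chromium alkoxide and frees the metal. The closest known reaction types are the chromium-catalysed enantioselective 2-(alkoxycarbonyl)allylation of aryl aldehydes with 2-(bromomethyl)acrylates under Nozaki–Hiyama–Kishi conditions with carbazole bis(oxazoline) ligands, and the indium- or chromium-mediated cyclisation of ω-formyl 2-(bromomethyl)alk-2-enoates to cis-2-(1-alkoxycarbonylvinyl)cycloalkanols; what is new is the intramolecular enantioselective use with an oxygen atom at the γ-position. The one ring closed is the dihydrofuran O1–C2–C3–C3a–C7a, formed by making C2–C3 in a 5-exo-trig attack on the formyl group in which the allyl double bond is exocyclic as well. C3 is set by the ligand, which decides the formyl face that is attacked (the Re face gives 3S), and C2 follows from C3 because the metal bridge holds the formyl oxygen and the allyl carbon Cα on the same side of the forming five-membered ring, so that only the cis isomer can come out of the closed transition state whatever the enol ether geometry. The step needs γ- over α-attack (the α-mode would need a seven-membered ring through a four-centre array), aldehyde over ketone (inherent to allylchromium reagents), ring closure over intermolecular addition (0.01 M, slow addition) and silylation over lactonisation of the cis alkoxide onto the ester (excess Et3SiCl).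

Step 5
Reactants: 8 methyl 2-[(2S,3S)-5-acetyl-3-(triethylsilyloxy)-2,3-dihydrobenzofuran-2-yl]acrylate
Product: 9 methyl 2-[(2S,3S)-5-[(S)-1-hydroxyethyl]-3-(triethylsilyloxy)-2,3-dihydrobenzofuran-2-yl]acrylate
Conditions: RuCl[(S,S)-TsDPEN](p-cymene) (1 mol %), HCO2H/Et3N (1:1), CH2Cl2, 25 °C
Reagents that add atoms: none
Why: Noyori–Ikariya asymmetric transfer hydrogenation of an aryl methyl ketone, for which the (S,S)-catalyst should give the (S)-1-arylethanol under pure catalyst control because the ring stereocentres are remote, while the amine-rich formate medium spares the silyl ether, the silyl ether blocks lactonisation and the methacrylate-type ester is not a substrate of the ruthenium hydride.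

Step 6
Reactants: 9 methyl 2-[(2S,3S)-5-[(S)-1-hydroxyethyl]-3-(triethylsilyloxy)-2,3-dihydrobenzofuran-2-yl]acrylate; 10 angelic acid, (Z)-2-methylbut-2-enoic acid
Product: 12 methyl 2-[(2S,3S)-5-[(S)-1-{[(Z)-2-methylbut-2-enoyl]oxy}ethyl]-3-(triethylsilyloxy)-2,3-dihydrobenzofuran-2-yl]acrylate, via mixed anhydride 11 (not isolated)
Conditions: 10, 2,4,6-Cl3C6H2COCl, Et3N, toluene, rt; then 9, 75 °C (no DMAP)
Reagents that add atoms: none
Why: Yamaguchi-type mixed-anhydride esterification run without a nucleophilic pyridine catalyst, which is what should keep the angeloyl unit from isomerising to tigloyl, and since only the acyl–O bond forms, the (S) configuration at C1′ is kept.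

Step 7
Reactants: 12 methyl 2-[(2S,3S)-5-[(S)-1-{[(Z)-2-methylbut-2-enoyl]oxy}ethyl]-3-(triethylsilyloxy)-2,3-dihydrobenzofuran-2-yl]acrylate
Product: 14 methyl 2-[(2S,3S)-3-acetoxy-5-[(S)-1-{[(Z)-2-methylbut-2-enoyl]oxy}ethyl]-2,3-dihydrobenzofuran-2-yl]acrylate (CNP0168827.1), via hydroxy ester 13 (not isolated)
Conditions: Et3N·3HF, THF, 0 °C → rt; then pyridine, Ac2O, DMAP (cat.), 0 °C
Reagents that add atoms: acetic anhydride, CC(=O)OC(C)=O
Why: Fluoride cleavage of the Si–O bond followed in the same flask by DMAP-catalysed acetylation, both at oxygen so that C3 keeps its configuration, with the fast acetylation at 0 °C expected to outrun attack of the cis hydroxyl on the conjugated methyl ester and the buffered fluoride too mild to ionise either benzylic C–O bond.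

**Compound list**
1 | methyl 2-(bromomethyl)acrylate | C=C(CBr)C(=O)OC | starting material
2 | methyl 2,3-dibromo-2-(bromomethyl)propanoate | COC(=O)C(Br)(CBr)CBr | intermediate
3 | methyl (Z)-3-bromo-2-(bromomethyl)acrylate | COC(=O)/C(CBr)=C/Br | intermediate
4 | 5-acetyl-2-hydroxybenzaldehyde (5-acetylsalicylaldehyde) | CC(=O)c1ccc(O)c(C=O)c1 | starting material
5 | methyl (E)-2-(acetoxymethyl)-3-bromoacrylate | COC(=O)/C(COC(C)=O)=C/Br | intermediate
6 | methyl (E)-2-(acetoxymethyl)-3-(4-acetyl-2-formylphenoxy)acrylate | COC(=O)/C(COC(C)=O)=C/Oc1ccc(C(C)=O)cc1C=O | intermediate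
7 | methyl (Z)-2-(bromomethyl)-3-(4-acetyl-2-formylphenoxy)acrylate | COC(=O)/C(CBr)=C/Oc1ccc(C(C)=O)cc1C=O | intermediate
8 | methyl 2-[(2S,3S)-5-acetyl-3-(triethylsilyloxy)-2,3-dihydrobenzofuran-2-yl]acrylate | C=C(C(=O)OC)[C@@H]1Oc2ccc(C(C)=O)cc2[C@@H]1O[Si](CC)(CC)CC | intermediate
9 | methyl 2-[(2S,3S)-5-[(S)-1-hydroxyethyl]-3-(triethylsilyloxy)-2,3-dihydrobenzofuran-2-yl]acrylate | C=C(C(=O)OC)[C@@H]1Oc2ccc([C@H](C)O)cc2[C@@H]1O[Si](CC)(CC)CC | intermediate
10 | angelic acid, (Z)-2-methylbut-2-enoic acid | C/C=C(/C)C(=O)O | starting material
11 | (Z)-2-methylbut-2-enoic 2,4,6-trichlorobenzoic anhydride | C/C=C(/C)C(=O)OC(=O)c1c(Cl)cc(Cl)cc1Cl | intermediate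
12 | methyl 2-[(2S,3S)-5-[(S)-1-{[(Z)-2-methylbut-2-enoyl]oxy}ethyl]-3-(triethylsilyloxy)-2,3-dihydrobenzofuran-2-yl]acrylate | C=C(C(=O)OC)[C@@H]1Oc2ccc([C@H](C)OC(=O)/C(C)=C\C)cc2[C@@H]1O[Si](CC)(CC)CC | intermediate
13 | methyl 2-[(2S,3S)-3-hydroxy-5-[(S)-1-{[(Z)-2-methylbut-2-enoyl]oxy}ethyl]-2,3-dihydrobenzofuran-2-yl]acrylate | C=C(C(=O)OC)[C@@H]1Oc2ccc([C@H](C)OC(=O)/C(C)=C\C)cc2[C@@H]1O | intermediate
14 | methyl 2-[(2S,3S)-3-acetoxy-5-[(S)-1-{[(Z)-2-methylbut-2-enoyl]oxy}ethyl]-2,3-dihydrobenzofuran-2-yl]acrylate (CNP0168827.1) | C=C(C(=O)OC)[C@@H]1Oc2ccc([C@H](C)OC(=O)/C(C)=C\C)cc2[C@@H]1OC(C)=O | target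

Total step count: 7. Longest linear sequence: 7 (1 → 3 → 6 → 7 → 8 → 9 → 12 → 14); 4 enters at step 2 and 10 at step 6.

**Steps most likely to fail**

Step 4 (key step, new method). The ligand may not control the formyl face well in the intramolecular mode. The chromium alkoxide may lactonise onto the ester before it is silylated. Intermolecular addition, pinacol coupling or reductive dimerisation of the bromide may take over at practical concentrations. The fallback uses known chemistry and sets out from 7. Indium powder in THF/H2O at rt (intramolecular Barbier allylation, the known cyclisation of ω-formyl 2-(bromomethyl)acrylates, cis for the same geometric reason) should give racemic methyl 2-[(2S*,3S*)-5-acetyl-3-hydroxy-2,3-dihydrobenzofuran-2-yl]acrylate F1. Ac2O/pyridine at 0 °C would then give the racemic acetate, methyl 2-[(2S*,3S*)-3-acetoxy-5-acetyl-2,3-dihydrobenzofuran-2-yl]acrylate F2. Candida antarctica lipase B with n-butanol in MTBE should cleave only the acetate that has the shape of (R)-1-indanyl acetate (Kazlauskas rule), which is the (3S) series, and release methyl 2-[(2S,3S)-5-acetyl-3-hydroxy-2,3-dihydrobenzofuran-2-yl]acrylate F3. If the enzyme preferred the other enantiomer, F1 would instead be acylated with vinyl acetate and F3 recovered as the unreacted alcohol. Et3SiCl/imidazole would then give 8, where the route is rejoined. Half of the material is given up.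

Step 2. The phenoxide may attack the allylic carbon instead of the vinylic one, substitution may go twice, or the intermediate enolate may add to the neighbouring formyl group. The fallback builds the enol ether first and brings in the CH2OAc carbon afterwards; it sets out from 4. Addition to methyl propiolate (N-methylmorpholine cat., CH2Cl2) should give methyl (E)-3-(4-acetyl-2-formylphenoxy)acrylate F4. Br2 and then Et3N, by way of the dibromide, methyl 2,3-dibromo-3-(4-acetyl-2-formylphenoxy)propanoate F5, should give methyl (Z)-2-bromo-3-(4-acetyl-2-formylphenoxy)acrylate F6. Migita–Kosugi–Stille coupling with Bu3SnCH2OAc [Pd2(dba)3 (zerovalent palladium), P(2-furyl)3, toluene, 90 °C] would give 6, where the route is rejoined.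

Step 3. The Lewis acid may ionise the vinylogous acetal at the wrong bond, so that the aryloxy group is lost, or the labile bromide may hydrolyse on work-up. The fallback makes the bromide from the alcohol under neutral conditions and never passes through the acetate; it sets out from 3. Hydrolysis of the allylic bromide (CaCO3, dioxane/H2O, 60 °C) should give methyl (E)-3-bromo-2-(hydroxymethyl)acrylate F7. Vinylic substitution with 4 (K2CO3, DMF) would give methyl (E)-2-(hydroxymethyl)-3-(4-acetyl-2-formylphenoxy)acrylate F8. NBS/PPh3 (CH2Cl2, −20 °C, Appel-type bromination) would give 7, where the route is rejoined.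

**Further compounds**
F1 | step 4 | racemic methyl 2-[(2S*,3S*)-5-acetyl-3-hydroxy-2,3-dihydrobenzofuran-2-yl]acrylate (one enantiomer drawn) | C=C(C(=O)OC)[C@@H]1Oc2ccc(C(C)=O)cc2[C@@H]1O
F2 | step 4 | racemic methyl 2-[(2S*,3S*)-3-acetoxy-5-acetyl-2,3-dihydrobenzofuran-2-yl]acrylate (one enantiomer drawn) | C=C(C(=O)OC)[C@@H]1Oc2ccc(C(C)=O)cc2[C@@H]1OC(C)=O
F3 | step 4 | methyl 2-[(2S,3S)-5-acetyl-3-hydroxy-2,3-dihydrobenzofuran-2-yl]acrylate (single enantiomer) | C=C(C(=O)OC)[C@@H]1Oc2ccc(C(C)=O)cc2[C@@H]1O
F4 | step 2 | methyl (E)-3-(4-acetyl-2-formylphenoxy)acrylate | COC(=O)/C=C/Oc1ccc(C(C)=O)cc1C=O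
F5 | step 2 | methyl 2,3-dibromo-3-(4-acetyl-2-formylphenoxy)propanoate (mixture of diastereomers) | COC(=O)C(Br)C(Br)Oc1ccc(C(C)=O)cc1C=O
F6 | step 2 | methyl (Z)-2-bromo-3-(4-acetyl-2-formylphenoxy)acrylate | COC(=O)/C(Br)=C/Oc1ccc(C(C)=O)cc1C=O
F7 | step 3 | methyl (E)-3-bromo-2-(hydroxymethyl)acrylate | COC(=O)/C(CO)=C/Br
F8 | step 3 | methyl (E)-2-(hydroxymethyl)-3-(4-acetyl-2-formylphenoxy)acrylate | COC(=O)/C(CO)=C/Oc1ccc(C(C)=O)cc1C=O
A1 | direct plan | 5-bromobenzofuran-3(2H)-one | O=C1COc2ccc(Br)cc21
A2 | direct plan | diethyl [(3S,3aR,8bS)-7-bromo-2-oxo-2,3,3a,8b-tetrahydrofuro[3,2-b]benzofuran-3-yl]phosphonate | O=C1[C@@H](P(=O)(OCC)OCC)[C@@H]2Oc3ccc(Br)cc3[C@@H]2O1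
A3 | direct plan | (3aS,8bS)-7-[(S)-1-(tert-butyldimethylsilyloxy)ethyl]-3-methylene-3a,8b-dihydrofuro[3,2-b]benzofuran-2(3H)-one | O=C1C(=C)[C@@H]2Oc3ccc([C@H](C)O[Si](C)(C)C(C)(C)C)cc3[C@@H]2O1
A4 | direct plan | methyl 2-[(2S,3S)-5-[(S)-1-(tert-butyldimethylsilyloxy)ethyl]-3-hydroxy-2,3-dihydrobenzofuran-2-yl]acrylate | C=C(C(=O)OC)[C@@H]1Oc2ccc([C@H](C)O[Si](C)(C)C(C)(C)C)cc2[C@@H]1O
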